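The furofuran is disconnected at the O–C9 bond of ring B (O–C7′–C8′–C8–C9, bearing the 3,4-dimethoxyphenyl group). The key step exploits that the quaternary, oxygen-bearing C8 with its two oxygenated one-carbon arms C7 and C9 is a masked 3-substituted oxetan-3-ol: under a chiral phosphoric acid the C7′ hydroxyl opens one of the two diastereotopic oxetane CH2–O bonds, which in one operation closes ring B, fixes C8 and releases C7 as a hydroxymethyl group for later arylation and closure of ring A (O–C7–C8–C8′–C9′). The precursor is a 3-silyloxyoxetane carrying an Evans syn-aldol side chain with free C7′–OH and silylated C9′–OH.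

Key step: step 7

Remarks on the chemistry:
- Lignan numbering is used throughout; TBS = tert-butyldimethylsilyl.
- The matched enantiomer of the phosphoric acid is the catalyst for step 7; one calibration run settles the choice.
- The tertiary C8 oxygen is carried as a TBS ether. It is bulkier than a smaller trialkylsilyl group and less prone to 1,2-migration onto the freed C7 hydroxyl.
- The phenol is carried as an allyl ether. Hydrogenolytic removal of a benzyl ether would compete with hydrogenolysis of the two benzylic ring C–O bonds of the furofuran.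

Step 1
Reactants: 1 (S)-4-benzyl-2-oxazolidinone
Product: 2 (S)-3-acetyl-4-benzyl-2-oxazolidinone
Conditions: Ac2O, Et3N, DMAP (cat.), CH2Cl2, rt
Reagents that add atoms: acetic anhydride, CC(=O)OC(C)=O
Why: DMAP-catalysed N-acylation of the oxazolidinone by the anhydride is a standard imide synthesis that needs no strong base and leaves the benzyl-bearing stereocentre untouched.

Step 2
Reactants: 2 (S)-3-acetyl-4-benzyl-2-oxazolidinone; 3 oxetan-3-one
Product: 6 (S)-4-benzyl-3-[2-(3-hydroxyoxetan-3-yl)acetyl]oxazolidin-2-one, via lithium enolate 4 (not isolated), via lithium aldolate 5 (not isolated)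
Conditions: LiN(SiMe3)2, THF, −78 °C; then 3, −78 °C; AcOH quench at −78 °C
Reagents that add atoms: none
Why: Acetate aldol addition of the lithium imide enolate to the strained, strongly electrophilic and symmetric ketone, with a cold acidic quench to forestall retro-aldol and alkoxide attack on the auxiliary carbonyl, creates no stereocentre and installs C7, C8, C9 and the C8 oxygen in one piece.

Step 3
Reactants: 6 (S)-4-benzyl-3-[2-(3-hydroxyoxetan-3-yl)acetyl]oxazolidin-2-one
Product: 7 (S)-4-benzyl-3-{2-[3-(TBS-oxy)oxetan-3-yl]acetyl}oxazolidin-2-one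
Conditions: TBSOTf, 2,6-lutidine, CH2Cl2, −78 to 0 °C
Reagents that add atoms: tert-butyldimethylsilyl triflate, CC(C)(C)[Si](C)(C)OS(=O)(=O)C(F)(F)F
Why: Silylation of the tertiary alcohol with a silyl triflate and 2,6-lutidine at low temperature blocks retro-aldol, and the bulky TBS group is chosen because it later biases the ring opening and resists migration to the C7 hydroxyl.

Step 4
Reactants: 7 (S)-4-benzyl-3-{2-[3-(TBS-oxy)oxetan-3-yl]acetyl}oxazolidin-2-one; 8 veratraldehyde (3,4-dimethoxybenzaldehyde)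
Product: 11 (S)-4-benzyl-3-[(2R,3S)-2-[3-(TBS-oxy)oxetan-3-yl]-3-(3,4-dimethoxyphenyl)-3-hydroxypropanoyl]oxazolidin-2-one, via dibutylboron Z-enolate 9 (not isolated), via dibutylboron aldolate 10 (not isolated)
Conditions: Bu2BOTf, i-Pr2NEt, CH2Cl2, −78 to 0 °C; then 8, −78 to 0 °C; pH 7 buffer, MeOH, 30% H2O2, 0 °C
Reagents that add atoms: none
Why: Evans boron syn-aldol reaction, in which the Z-dibutylboron enolate reacts through a closed Zimmerman–Traxler chair and the (S)-benzyl group of the auxiliary blocks one enolate face, setting C8′ as R and C7′ as S (2,3-syn) in one step.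

Step 5
Reactants: 11 (S)-4-benzyl-3-[(2R,3S)-2-[3-(TBS-oxy)oxetan-3-yl]-3-(3,4-dimethoxyphenyl)-3-hydroxypropanoyl]oxazolidin-2-one
Product: 12 (1S,2R)-2-[3-(TBS-oxy)oxetan-3-yl]-1-(3,4-dimethoxyphenyl)propane-1,3-diol
Conditions: LiBH4, H2O (1 equiv), Et2O/THF, 0 °C
Reagents that add atoms: none
Why: Reductive cleavage of the N-acyl oxazolidinone with LiBH4 attacks the exocyclic carbonyl and gives the primary C9′ alcohol without touching C7′, C8′ or the oxetane, and auxiliary 1 is recovered.

Step 6
Reactants: 12 (1S,2R)-2-[3-(TBS-oxy)oxetan-3-yl]-1-(3,4-dimethoxyphenyl)propane-1,3-diol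
Product: 13 (1S,2R)-3-(TBS-oxy)-2-[3-(TBS-oxy)oxetan-3-yl]-1-(3,4-dimethoxyphenyl)propan-1-ol
Conditions: TBSCl, imidazole, CH2Cl2, 0 °C
Reagents that add atoms: tert-butyldimethylsilyl chloride, CC(C)(C)[Si](C)(C)Cl
Why: Chemoselective silylation of the primary C9′ hydroxyl over the hindered secondary benzylic one leaves the C7′ hydroxyl as the only free nucleophile, so that the C9′ oxygen cannot compete for the oxetane in step 7.

Step 7
Reactants: 13 (1S,2R)-3-(TBS-oxy)-2-[3-(TBS-oxy)oxetan-3-yl]-1-(3,4-dimethoxyphenyl)propan-1-ol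
Product: 14 [(3R,4R,5S)-3-(TBS-oxy)-4-[(TBS-oxy)methyl]-5-(3,4-dimethoxyphenyl)oxolan-3-yl]methanol
Conditions: TRIP [3,3′-bis(2,4,6-triisopropylphenyl)-1,1′-binaphthyl-2,2′-diyl hydrogen phosphate] (10 mol %, whichever enantiomer gives 14), toluene, 25 °C
Reagents that add atoms: none
Why: The phosphoric acid hydrogen-bonds to the oxetane oxygen while its phosphoryl oxygen holds the C7′ hydroxyl, which attacks one ring CH2 from the back in an SN2 displacement driven by release of four-membered-ring strain; the attacked carbon becomes C9 and the former oxetane oxygen stays on the other carbon as the C7 hydroxyl. The closest known reaction type is the Brønsted-acid-catalysed intramolecular desymmetrising opening of 3,3-disubstituted oxetanes by tethered alcohols, which gives 3-(hydroxymethyl)tetrahydrofurans and 1,4-dioxanes. Ring B closes in the 5-exo-tet mode, the breaking C–O bond lying outside the new ring. The new stereocentre C8 results from the choice between the two diastereotopic CH2 groups, which is governed by the chiral phosphate and supported by the substrate, since attack on the required CH2 keeps the bulky C8 silyloxy group next to H8′ and away from the C9′ silyloxymethyl group, leaving the C7 arm cis to C9′. The step needs chemoselectivity and configurational integrity: the C7′ hydroxyl is the only free nucleophile because O8 and O9′ are silylated, the SN2 event touches neither C7′ nor C8′, and the acid is too weak to ionise the veratryl carbinol, whose cation would re-close on either arm and erase the selection.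

Step 8
Reactants: 14 [(3R,4R,5S)-3-(TBS-oxy)-4-[(TBS-oxy)methyl]-5-(3,4-dimethoxyphenyl)oxolan-3-yl]methanol
Product: 15 (3S,4R,5S)-3-(TBS-oxy)-4-[(TBS-oxy)methyl]-5-(3,4-dimethoxyphenyl)oxolane-3-carbaldehyde
Conditions: Dess–Martin periodinane, pyridine, CH2Cl2, 0 °C to rt
Reagents that add atoms: none
Why: Dess–Martin oxidation converts the neopentyl-type primary alcohol into the aldehyde under non-basic conditions that do not shift the neighbouring silyl group, and C8 has no α-hydrogen to lose.

Step 9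
Reactants: 16 4-bromo-2-methoxyphenol
Product: 17 1-(allyloxy)-4-bromo-2-methoxybenzene
Conditions: allyl bromide, K2CO3, acetone, reflux
Reagents that add atoms: allyl bromide, C=CCBr
Why: Williamson ether synthesis on the phenoxide gives the allyl ether, a phenol protection that is removed at the end by zerovalent palladium and not by hydrogenolysis.

Step 10
Reactants: 15 (3S,4R,5S)-3-(TBS-oxy)-4-[(TBS-oxy)methyl]-5-(3,4-dimethoxyphenyl)oxolane-3-carbaldehyde; 17 1-(allyloxy)-4-bromo-2-methoxybenzene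
Product: 20 [4-(allyloxy)-3-methoxyphenyl]{(3S,4R,5S)-3-(TBS-oxy)-4-[(TBS-oxy)methyl]-5-(3,4-dimethoxyphenyl)oxolan-3-yl}methanol (both C7 epimers), via arylmagnesium bromide 18 (not isolated), via magnesium alkoxide 19 (not isolated)
Conditions: 17, Mg, I2 (cat.), THF, 40 °C; then 15, THF, −78 to 0 °C; sat. aq. NH4Cl
Reagents that add atoms: none
Why: Grignard addition of the aryl nucleophile to the non-enolisable aldehyde forms the C7–aryl bond, and the new carbinol centre C7 is deliberately left uncontrolled because both epimers converge on one benzylic cation in step 12, while any silyl shift between O7 and O8 is irrelevant since both silyl groups are removed in step 11.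

Step 11
Reactants: 20 [4-(allyloxy)-3-methoxyphenyl]{(3S,4R,5S)-3-(TBS-oxy)-4-[(TBS-oxy)methyl]-5-(3,4-dimethoxyphenyl)oxolan-3-yl}methanol
Product: 21 (3S,4R,5S)-3-{[4-(allyloxy)-3-methoxyphenyl](hydroxy)methyl}-5-(3,4-dimethoxyphenyl)-4-(hydroxymethyl)oxolan-3-ol (both C7 epimers)
Conditions: Bu4NF, THF, rt to 40 °C
Reagents that add atoms: none
Why: Fluoride-mediated desilylation removes both silyl ethers under conditions that cannot ionise either benzylic position, and the free, small tertiary C8 hydroxyl is wanted before ring closure because it favours the exo course of step 12.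

Step 12
Reactants: 21 (3S,4R,5S)-3-{[4-(allyloxy)-3-methoxyphenyl](hydroxy)methyl}-5-(3,4-dimethoxyphenyl)-4-(hydroxymethyl)oxolan-3-ol
Product: 22 (7R,8S,7′S,8′R)-4-(allyloxy)-3,3′,4′-trimethoxy-7,9′:7′,9-diepoxylignan-8-ol (cis-fused bicycle, both aryl groups exo, 8-OH cis to H8′)
Conditions: camphor-10-sulfonic acid (10 mol %), CH2Cl2, 0 °C
Reagents that add atoms: none
Why: Acid-catalysed SN1 cycloetherification, in which the p-alkoxybenzylic C7 cation formed from either carbinol epimer is trapped by the C9′ hydroxyl in a 5-exo-trig closure (cation taken in its quinone-methide form) that can only give the cis-fused bicycle, and C7 is set by capture on the face that places the aryl group on the convex side, eclipsed with the small C8 hydroxyl and not with the ring B methylene C9 (least allylic strain).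

Step 13
Reactants: 22 (7R,8S,7′S,8′R)-4-(allyloxy)-3,3′,4′-trimethoxy-7,9′:7′,9-diepoxylignan-8-ol
Product: 23 (7R,8S,7′S,8′R)-4-(allyloxy)-3,3′,4′-trimethoxy-7,9′:7′,9-diepoxylignan-8-yl acetate
Conditions: Ac2O, Et3N, DMAP (1 equiv), CH2Cl2, 40 °C
Reagents that add atoms: acetic anhydride, CC(=O)OC(C)=O
Why: DMAP-catalysed (Steglich-type) acylation is the standard way to esterify a hindered tertiary alcohol, runs under basic conditions that do not ionise the benzylic ethers, and meets only O8 because the phenol is still masked.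

Step 14
Reactants: 23 (7R,8S,7′S,8′R)-4-(allyloxy)-3,3′,4′-trimethoxy-7,9′:7′,9-diepoxylignan-8-yl acetate
Product: 24 (7R,8S,7′S,8′R)-4-hydroxy-3,3′,4′-trimethoxy-7,9′:7′,9-diepoxylignan-8-yl acetate (CNP0107105.1)
Conditions: Pd(PPh3)4 (5 mol %), morpholine, THF, rt
Reagents that add atoms: none
Why: Palladium-catalysed allyl transfer (Tsuji–Trost-type deallylation) from the aryl allyl ether to morpholine frees the phenol under neutral conditions that leave the tertiary acetate and both benzylic C–O bonds of the furofuran untouched.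

Compound list
1 | (S)-4-benzyl-2-oxazolidinone | O=C1OC[C@H](Cc2ccccc2)N1 | starting material
2 | (S)-3-acetyl-4-benzyl-2-oxazolidinone | CC(=O)N1[C@@H](Cc2ccccc2)COC1=O | intermediate
3 | oxetan-3-one | O=C1COC1 | starting material
4 | lithium enolate of 2 | [Li]OC(=C)N1[C@@H](Cc2ccccc2)COC1=O | intermediate (not isolated)
5 | lithium aldolate, the lithium alkoxide of 6 | [Li]OC1(CC(=O)N2[C@@H](Cc3ccccc3)COC2=O)COC1 | intermediate (not isolated)
6 | (S)-4-benzyl-3-[2-(3-hydroxyoxetan-3-yl)acetyl]oxazolidin-2-one | OC1(CC(=O)N2[C@@H](Cc3ccccc3)COC2=O)COC1 | intermediate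
7 | (S)-4-benzyl-3-{2-[3-(TBS-oxy)oxetan-3-yl]acetyl}oxazolidin-2-one | CC(C)(C)[Si](C)(C)OC1(CC(=O)N2[C@@H](Cc3ccccc3)COC2=O)COC1 | intermediate
8 | veratraldehyde (3,4-dimethoxybenzaldehyde) | COc1ccc(C=O)cc1OC | starting material
9 | dibutylboron Z-enolate of 7 | CCCCB(CCCC)O/C(=C\C1(O[Si](C)(C)C(C)(C)C)COC1)N1[C@@H](Cc2ccccc2)COC1=O | intermediate (not isolated)
10 | dibutylboron aldolate, the O-dibutylboryl derivative of 11 | O=C([C@@H](C1(O[Si](C)(C)C(C)(C)C)COC1)[C@H](OB(CCCC)CCCC)c1ccc(OC)c(OC)c1)N1[C@@H](Cc2ccccc2)COC1=O | intermediate (not isolated)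
11 | (S)-4-benzyl-3-[(2R,3S)-2-[3-(TBS-oxy)oxetan-3-yl]-3-(3,4-dimethoxyphenyl)-3-hydroxypropanoyl]oxazolidin-2-one (syn-aldol adduct) | O=C([C@@H](C1(O[Si](C)(C)C(C)(C)C)COC1)[C@H](O)c1ccc(OC)c(OC)c1)N1[C@@H](Cc2ccccc2)COC1=O | intermediate
12 | (1S,2R)-2-[3-(TBS-oxy)oxetan-3-yl]-1-(3,4-dimethoxyphenyl)propane-1,3-diol | OC[C@@H](C1(O[Si](C)(C)C(C)(C)C)COC1)[C@H](O)c1ccc(OC)c(OC)c1 | intermediate
13 | (1S,2R)-3-(TBS-oxy)-2-[3-(TBS-oxy)oxetan-3-yl]-1-(3,4-dimethoxyphenyl)propan-1-ol (precursor of the key step; C7′ S, C8′ R) | CC(C)(C)[Si](C)(C)OC[C@@H](C1(O[Si](C)(C)C(C)(C)C)COC1)[C@H](O)c1ccc(OC)c(OC)c1 | intermediate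
14 | [(3R,4R,5S)-3-(TBS-oxy)-4-[(TBS-oxy)methyl]-5-(3,4-dimethoxyphenyl)oxolan-3-yl]methanol (ring B; C7 hydroxymethyl cis to the C9′ arm, aryl trans to it) | OC[C@@]1(O[Si](C)(C)C(C)(C)C)CO[C@H](c2ccc(OC)c(OC)c2)[C@H]1CO[Si](C)(C)C(C)(C)C | intermediate
15 | (3S,4R,5S)-3-(TBS-oxy)-4-[(TBS-oxy)methyl]-5-(3,4-dimethoxyphenyl)oxolane-3-carbaldehyde | O=C[C@@]1(O[Si](C)(C)C(C)(C)C)CO[C@H](c2ccc(OC)c(OC)c2)[C@H]1CO[Si](C)(C)C(C)(C)C | intermediate
16 | 4-bromo-2-methoxyphenol | COc1cc(Br)ccc1O | starting material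
17 | 1-(allyloxy)-4-bromo-2-methoxybenzene | C=CCOc1ccc(Br)cc1OC | intermediate
18 | [4-(allyloxy)-3-methoxyphenyl]magnesium bromide | C=CCOc1ccc([Mg]Br)cc1OC | intermediate (not isolated)
19 | bromomagnesium alkoxide of 20 (both C7 epimers) | C=CCOc1ccc(C(O[Mg]Br)[C@@]2(O[Si](C)(C)C(C)(C)C)CO[C@H](c3ccc(OC)c(OC)c3)[C@H]2CO[Si](C)(C)C(C)(C)C)cc1OC | intermediate (not isolated)
20 | [4-(allyloxy)-3-methoxyphenyl]{(3S,4R,5S)-3-(TBS-oxy)-4-[(TBS-oxy)methyl]-5-(3,4-dimethoxyphenyl)oxolan-3-yl}methanol (both C7 epimers) | C=CCOc1ccc(C(O)[C@@]2(O[Si](C)(C)C(C)(C)C)CO[C@H](c3ccc(OC)c(OC)c3)[C@H]2CO[Si](C)(C)C(C)(C)C)cc1OC | intermediate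
21 | (3S,4R,5S)-3-{[4-(allyloxy)-3-methoxyphenyl](hydroxy)methyl}-5-(3,4-dimethoxyphenyl)-4-(hydroxymethyl)oxolan-3-ol (both C7 epimers) | C=CCOc1ccc(C(O)[C@@]2(O)CO[C@H](c3ccc(OC)c(OC)c3)[C@H]2CO)cc1OC | intermediate
22 | (7R,8S,7′S,8′R)-4-(allyloxy)-3,3′,4′-trimethoxy-7,9′:7′,9-diepoxylignan-8-ol | C=CCOc1ccc([C@H]2OC[C@@H]3[C@@H](c4ccc(OC)c(OC)c4)OC[C@]23O)cc1OC | intermediate
23 | (7R,8S,7′S,8′R)-4-(allyloxy)-3,3′,4′-trimethoxy-7,9′:7′,9-diepoxylignan-8-yl acetate | C=CCOc1ccc([C@H]2OC[C@@H]3[C@@H](c4ccc(OC)c(OC)c4)OC[C@]23OC(C)=O)cc1OC | intermediate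
24 | (7R,8S,7′S,8′R)-4-hydroxy-3,3′,4′-trimethoxy-7,9′:7′,9-diepoxylignan-8-yl acetate (CNP0107105.1) | COc1cc([C@H]2OC[C@@H]3[C@@H](c4ccc(OC)c(OC)c4)OC[C@]23OC(C)=O)ccc1O | target

Total step count: 14 (13 in the main line plus the one-step preparation of aryl bromide 17).
Longest linear sequence: 13 steps (steps 1–8 and 10–14, from 1).

Steps most likely to fail

Step 7. The catalyst may not discriminate well enough between the two diastereotopic oxetane methylene groups, or the selection may be lost through reversible ionisation of the veratryl C7′–O bond. The fallback sets out from 13 and comes back at 14. Ring B is closed with an achiral Brønsted acid (camphorsulfonic acid, CH2Cl2) without any demand on selectivity, which gives 14 together with its C8 epimer, [(3S,4R,5S)-3-(TBS-oxy)-4-[(TBS-oxy)methyl]-5-(3,4-dimethoxyphenyl)oxolan-3-yl]methanol F1. The two are separated by chromatography. F1 is then treated with BF3·OEt2 in CH2Cl2 at low temperature, which ionises the benzylic ring C–O bond reversibly, the known acid epimerisation of 2-aryltetrahydrofuran lignans. The open cation carries two constitutionally identical hydroxymethyl groups on C8 and re-closes on either, so F1 is converted back into a mixture with 14. Repeated separation and equilibration moves the material into 14, and C8 is then set under thermodynamic control with recycling instead of catalyst control.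

Step 4. The Lewis-acidic boron triflate may open the oxetane, or the addition of the hindered enolate to the electron-rich aldehyde may stall. The fallback sets out from oxetan-3-one 3 and comes back at diol 12. Steps 1 to 3 are repeated with the antipodal auxiliary (R)-4-benzyl-2-oxazolidinone F2, giving (R)-3-acetyl-4-benzyl-2-oxazolidinone F3, the ketone adduct (R)-4-benzyl-3-[2-(3-hydroxyoxetan-3-yl)acetyl]oxazolidin-2-one F4 and its silyl ether (R)-4-benzyl-3-{2-[3-(TBS-oxy)oxetan-3-yl]acetyl}oxazolidin-2-one F5. The lithium enolate of F5 (LiN(i-Pr)2, THF, −78 °C) is C-acylated with 3,4-dimethoxybenzoyl chloride. This asymmetric enolate acylation follows the facial sense of enolate alkylation, which is opposite to that of the boron aldol, hence the antipodal auxiliary. It gives the β-keto imide (R)-4-benzyl-3-[(2S)-2-[3-(TBS-oxy)oxetan-3-yl]-3-(3,4-dimethoxyphenyl)-3-oxopropanoyl]oxazolidin-2-one F6. Chelation-controlled reduction with Zn(BH4)2 should deliver the syn β-hydroxy imide (R)-4-benzyl-3-[(2R,3S)-2-[3-(TBS-oxy)oxetan-3-yl]-3-(3,4-dimethoxyphenyl)-3-hydroxypropanoyl]oxazolidin-2-one F7, which has the C8′ and C7′ configuration of 11. LiBH4 as in step 5 then releases 12. No boron triflate is used, and the electrophile is an acid chloride instead of an aldehyde.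

Step 12. Capture of the C7 cation may show poor facial selectivity, ring B may epimerise at C7′ by ionisation under the same acid, or the cation next to the tertiary carbinol may undergo a 1,2-shift. The fallback sets out from 20 and comes back at 22. Dess–Martin oxidation gives the aryl ketone [4-(allyloxy)-3-methoxyphenyl]{(3S,4R,5S)-3-(TBS-oxy)-4-[(TBS-oxy)methyl]-5-(3,4-dimethoxyphenyl)oxolan-3-yl}methanone F8. Reduction with LiBH(s-Bu)3 under Felkin–Anh control (silyloxy group anti to the hydride, approach past the ring methylene C9) should give the single (7R)-carbinol of 20, F9. Bu4NF then gives the (7R)-triol of 21, F10. Selective tosylation of the primary C9′ hydroxyl (TsCl, pyridine, 0 °C) gives the monotosylate F11. NaH in THF closes ring A by Williamson etherification (5-exo-tet at C9′), with C7 acting as the nucleophile and keeping its configuration, to give 22 without any cation.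

Further compounds
F1 | step 7 | [(3S,4R,5S)-3-(TBS-oxy)-4-[(TBS-oxy)methyl]-5-(3,4-dimethoxyphenyl)oxolan-3-yl]methanol (C8 epimer of 14) | OC[C@]1(O[Si](C)(C)C(C)(C)C)CO[C@H](c2ccc(OC)c(OC)c2)[C@H]1CO[Si](C)(C)C(C)(C)C
F2 | step 4 | (R)-4-benzyl-2-oxazolidinone | O=C1OC[C@@H](Cc2ccccc2)N1
F3 | step 4 | (R)-3-acetyl-4-benzyl-2-oxazolidinone | CC(=O)N1[C@H](Cc2ccccc2)COC1=O
F4 | step 4 | (R)-4-benzyl-3-[2-(3-hydroxyoxetan-3-yl)acetyl]oxazolidin-2-one | OC1(CC(=O)N2[C@H](Cc3ccccc3)COC2=O)COC1
F5 | step 4 | (R)-4-benzyl-3-{2-[3-(TBS-oxy)oxetan-3-yl]acetyl}oxazolidin-2-one | CC(C)(C)[Si](C)(C)OC1(CC(=O)N2[C@H](Cc3ccccc3)COC2=O)COC1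
F6 | step 4 | (R)-4-benzyl-3-[(2S)-2-[3-(TBS-oxy)oxetan-3-yl]-3-(3,4-dimethoxyphenyl)-3-oxopropanoyl]oxazolidin-2-one | O=C([C@@H](C1(O[Si](C)(C)C(C)(C)C)COC1)C(=O)c1ccc(OC)c(OC)c1)N1[C@H](Cc2ccccc2)COC1=O
F7 | step 4 | (R)-4-benzyl-3-[(2R,3S)-2-[3-(TBS-oxy)oxetan-3-yl]-3-(3,4-dimethoxyphenyl)-3-hydroxypropanoyl]oxazolidin-2-one | O=C([C@@H](C1(O[Si](C)(C)C(C)(C)C)COC1)[C@H](O)c1ccc(OC)c(OC)c1)N1[C@H](Cc2ccccc2)COC1=O
F8 | step 12 | [4-(allyloxy)-3-methoxyphenyl]{(3S,4R,5S)-3-(TBS-oxy)-4-[(TBS-oxy)methyl]-5-(3,4-dimethoxyphenyl)oxolan-3-yl}methanone | C=CCOc1ccc(C(=O)[C@@]2(O[Si](C)(C)C(C)(C)C)CO[C@H](c3ccc(OC)c(OC)c3)[C@H]2CO[Si](C)(C)C(C)(C)C)cc1OC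
F9 | step 12 | (R)-[4-(allyloxy)-3-methoxyphenyl]{(3S,4R,5S)-3-(TBS-oxy)-4-[(TBS-oxy)methyl]-5-(3,4-dimethoxyphenyl)oxolan-3-yl}methanol | C=CCOc1ccc([C@@H](O)[C@@]2(O[Si](C)(C)C(C)(C)C)CO[C@H](c3ccc(OC)c(OC)c3)[C@H]2CO[Si](C)(C)C(C)(C)C)cc1OC
F10 | step 12 | (3S,4R,5S)-3-{(R)-[4-(allyloxy)-3-methoxyphenyl](hydroxy)methyl}-5-(3,4-dimethoxyphenyl)-4-(hydroxymethyl)oxolan-3-ol | C=CCOc1ccc([C@@H](O)[C@@]2(O)CO[C@H](c3ccc(OC)c(OC)c3)[C@H]2CO)cc1OC
F11 | step 12 | primary 4-methylbenzenesulfonate of F10 at the C9′ hydroxymethyl group | C=CCOc1ccc([C@@H](O)[C@@]2(O)CO[C@H](c3ccc(OC)c(OC)c3)[C@H]2COS(=O)(=O)c4ccc(C)cc4)cc1OC
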